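You can't integrate this flask on an envelope, since the capture of open intermediate runs on a c(second intermediate) that is itself climbing. So here is the quick number you asked for, with that curve replaced by its mean.

substrate 0.010 M; partner 1.80 equiv; time 15 min

* the target standing at 15 min, as a percentage of the substrate charged
* the homo product standing at 15 min, as a percentage of the substrate charged

    open intermediate + second intermediate → target (k1 = 550 /M/s)
    partner → second intermediate (k2 = 0.20 /s)
    2 open intermediate → homo product (k3 = 800 /M/s)
    open intermediate → side product (k4 = 0.10 /s)
    partner → decomposition product (k5 = 1.6 × 10⁻⁴ /s)
    substrate ⇌ open intermediate (K6 = 0.21, k6 = 0.10 /s)

- percent here means substrate units held: one homo product counts as two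
- where a step has two of a species, its rate is k times that concentration squared, and two are used at each turn
- run time (flask): 15 min

Weight c(second intermediate) by the moment each substrate opens, counting all opened substrate as captured. That gives m, the opening-weighted mean of c(second intermediate):

m = 0.0180 M × 0.667 − 0.00500 M = 0.007000 M

Capture is then pseudo-first-order at 3.85 /s, and I drop closing back, which at 0.476 /s is slower. With open intermediate near opening over capture, at mean c(substrate), the losses per target are:

side product: 0.10 /s / 3.85 /s = 0.0260

homo product, in substrate units: 0.0540

The run far outlasts the opening half-life of 0.116 min, so I commit to 92.6 % target and 5.00 % homo product.

Your forecast says 91 % and 6 %, on the ground that “The homo product forms mainly in the first few seconds”. My reckoning gives more target and less homo product.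

The flask gives 92.3 % target and 5.42 % homo product, so the forecast stands. With all else held, homo product has moved by 5 points once partner falls to 1.15 equiv or rises to 11.4 equiv, so a shift in partner of that size is what a run would have to show against the forecast. Read back from side product over target, the flask's capture ran at an effective c(second intermediate) of 0.007381 M, which is a mean weighted otherwise than m of 0.00700 M, though close to it.

In the neighbour flask at 0.025 M substrate, on the same equivalents of partner, m becomes 0.01750 M, which gives 1.01 % side product and 2.09 % homo product. That neighbour computes to 1.06 % and 3.89 %, so the mean holds for side product and falls short on homo product.

All constants were set for the occasion; the rest is arithmetic.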